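**Retrosynthetic overview**

1. Testudinariol A is C2-symmetric; both cyclopentanols are disconnected at the carbinol-carbon/isopropenyl-carbon bond by a type 1 intramolecular carbonyl-ene reaction, giving the bis(6-methylhept-5-enal) 26 that already carries both oxanes.
2. Both oxanes are disconnected at the C-2/C-3 bond: a primary radical at oxane C-3 closes onto C-2 of a β-alkoxyacrylimide (step 19), forming two rings and four stereocentres in one operation.
3. Enabling feature: in each half the oxane O-1 and C-2 lie β to the cyclopentanol carbinol carbon (O-1–C-2–C-5 of the cyclopentane–C-1 of the cyclopentane); with that carbon at the acyl level this is a β-alkoxyacrylate whose β-carbon is oxane C-2, while oxane C-3 is a plain CH2 two bonds from the exocyclic C-5 alkene and C-6 is unsubstituted.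
4. The bis-acceptor 18 is assembled one terminus at a time: two Still–Gennari olefinations with phosphonate 3 (on 4,4-dimethoxybutanal 5, then on aldehyde 9) build the (Z,Z)-octa-2,6-diene core with its two allylic oxygens differentiated (one as a 4-methoxybenzyl ether), and each oxygen is O-vinylated in turn with chloroacrylate 15.
5. Ring order: both oxanes (step 19), then both cyclopentanes (step 22).

Key step: step 19

Remarks and assumptions
- Oxane numbering throughout: O-1, C-2 (bears the side chain), C-3, C-4, C-5 (alkylidene), C-6.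
- The sense of induction of the magnesium/bis(oxazoline) complex in step 19 is checked in a model cyclization; the route is written for the ligand enantiomer that gives R at C-2 of each oxane.
- Phosphonate 3 is made once and used in steps 3 and 7; chloroacrylate 15 is made once and used in steps 12 and 14. Each of these four steps consumes one equivalent of the fragment.
- From step 15 on, each step converts both identical termini of the C2-symmetric intermediate in one operation; the half-converted species is numbered only in the key step.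
- Compound 14 reacts as its hydroxymethylene enol; 15 is used as the E/Z mixture.

**Route**

Step 1
Reactants: 1 methyl 2-[bis(2,2,2-trifluoroethoxy)phosphoryl]acetate; 2 tert-butyl(2-iodoethoxy)dimethylsilane
Product: 3 methyl 2-[bis(2,2,2-trifluoroethoxy)phosphoryl]-4-[(tert-butyldimethylsilyl)oxy]butanoate
Conditions: NaH, DMF, 0 °C to rt
Reagents that add atoms: none
Why: SN2 C-alkylation of the stabilized phosphonoacetate anion by a primary iodide; the new centre is racemic and disappears in the olefinations of steps 3 and 7.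

Step 2
Reactants: 4 methyl 4,4-dimethoxybutanoate
Product: 5 4,4-dimethoxybutanal
Conditions: iBu2AlH (1.05 equiv), CH2Cl2, −78 °C; MeOH, then aq. potassium sodium tartrate
Reagents that add atoms: none
Why: partial reduction of a methyl ester stops at the aldehyde because the tetrahedral aluminium hemiacetal survives at −78 °C until the quench, and the dimethyl acetal is inert.

Step 3
Reactants: 3 methyl 2-[bis(2,2,2-trifluoroethoxy)phosphoryl]-4-[(tert-butyldimethylsilyl)oxy]butanoate; 5 4,4-dimethoxybutanal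
Product: 6 methyl (2Z)-2-{2-[(tert-butyldimethylsilyl)oxy]ethyl}-6,6-dimethoxyhex-2-enoate
Conditions: KN(SiMe3)2, 18-crown-6, THF, −78 °C
Reagents that add atoms: none
Why: Still–Gennari variant of the Horner–Wadsworth–Emmons reaction, in which fast irreversible elimination from the kinetic adduct of the electron-poor phosphonate should place the ester cis to the chain (Z); the single alkene can be purified to one isomer before the second is made.

Step 4
Reactants: 6 methyl (2Z)-2-{2-[(tert-butyldimethylsilyl)oxy]ethyl}-6,6-dimethoxyhex-2-enoate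
Product: 7 (2Z)-2-{2-[(tert-butyldimethylsilyl)oxy]ethyl}-6,6-dimethoxyhex-2-en-1-ol
Conditions: iBu2AlH (2.2 equiv), CH2Cl2, −78 °C; aq. potassium sodium tartrate
Reagents that add atoms: none
Why: 1,2-reduction of the enoate to the allylic alcohol leaves the alkene geometry, the acetal and the silyl ether untouched.

Step 5
Reactants: 7 (2Z)-2-{2-[(tert-butyldimethylsilyl)oxy]ethyl}-6,6-dimethoxyhex-2-en-1-ol
Product: 8 1-({[(2Z)-2-{2-[(tert-butyldimethylsilyl)oxy]ethyl}-6,6-dimethoxyhex-2-en-1-yl]oxy}methyl)-4-methoxybenzene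
Conditions: NaH, 4-methoxybenzyl chloride, Bu4NI (cat.), THF/DMF, 0 °C to rt
Reagents that add atoms: 4-methoxybenzyl chloride, COc1ccc(CCl)cc1
Why: Williamson etherification masks the first allylic oxygen as a 4-methoxybenzyl ether, which tolerates mild acid, strong base and hydride and is removed oxidatively, so the two allylic oxygens of the core stay distinguishable.

Step 6
Reactants: 8 1-({[(2Z)-2-{2-[(tert-butyldimethylsilyl)oxy]ethyl}-6,6-dimethoxyhex-2-en-1-yl]oxy}methyl)-4-methoxybenzene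
Product: 9 (4Z)-5-{2-[(tert-butyldimethylsilyl)oxy]ethyl}-6-[(4-methoxybenzyl)oxy]hex-4-enal
Conditions: pyridinium p-toluenesulfonate (cat.), acetone/H2O, 40 °C
Reagents that add atoms: water, O
Why: mild acid-catalysed hydrolysis of the dimethyl acetal frees the aldehyde while the primary silyl ether and the 4-methoxybenzyl ether survive.

Step 7
Reactants: 9 (4Z)-5-{2-[(tert-butyldimethylsilyl)oxy]ethyl}-6-[(4-methoxybenzyl)oxy]hex-4-enal; 3 methyl 2-[bis(2,2,2-trifluoroethoxy)phosphoryl]-4-[(tert-butyldimethylsilyl)oxy]butanoate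
Product: 10 methyl (2Z,6Z)-2,7-bis{2-[(tert-butyldimethylsilyl)oxy]ethyl}-8-[(4-methoxybenzyl)oxy]octa-2,6-dienoate
Conditions: KN(SiMe3)2, 18-crown-6, THF, −78 °C
Reagents that add atoms: none
Why: a second Still–Gennari olefination sets the second Z-trisubstituted alkene by the same kinetic control, on an aldehyde that already carries the first alkene as a single isomer.

Step 8
Reactants: 10 methyl (2Z,6Z)-2,7-bis{2-[(tert-butyldimethylsilyl)oxy]ethyl}-8-[(4-methoxybenzyl)oxy]octa-2,6-dienoate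
Product: 11 (2Z,6Z)-2,7-bis{2-[(tert-butyldimethylsilyl)oxy]ethyl}-8-[(4-methoxybenzyl)oxy]octa-2,6-dien-1-ol
Conditions: iBu2AlH (2.2 equiv), CH2Cl2, −78 °C; aq. potassium sodium tartrate
Reagents that add atoms: none
Why: 1,2-reduction of the enoate gives the second allylic alcohol as the only free hydroxyl group, with both alkene geometries and all ethers intact.

Step 9
Reactants: 12 methyl hex-5-enoate
Product: 13 methyl 6-methylhept-5-enoate
Conditions: second-generation Grubbs catalyst RuCl2(=CHPh)(PCy3)(H2IMes) (2 mol %), 2-methylbut-2-ene (excess), CH2Cl2, 40 °C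
Reagents that add atoms: 2-methylbut-2-ene, CC=C(C)C
Why: olefin cross-metathesis of a terminal alkene with 2-methylbut-2-ene installs the trisubstituted terminus with loss of propene.

Step 10
Reactants: 13 methyl 6-methylhept-5-enoate
Product: 14 methyl 2-formyl-6-methylhept-5-enoate
Conditions: LiN(iPr)2, THF, −78 °C; HCO2Me, −78 to 0 °C; aq. NH4Cl
Reagents that add atoms: methyl formate, COC=O
Why: crossed Claisen condensation of the ester enolate with a non-enolizable formate gives the α-formyl ester, held as its hydroxymethylene enol.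

Step 11
Reactants: 14 methyl 2-formyl-6-methylhept-5-enoate
Product: 15 methyl 3-chloro-2-(4-methylpent-3-en-1-yl)prop-2-enoate
Conditions: (COCl)2, DMF (cat.), 2,6-lutidine, CH2Cl2, 0 °C
Reagents that add atoms: oxalyl chloride, O=C(Cl)C(Cl)=O
Why: Vilsmeier-type chlorination turns the vinylogous acid into a vinylogous acid chloride, with lutidine trapping HCl to protect the trisubstituted alkene.

Step 12
Reactants: 11 (2Z,6Z)-2,7-bis{2-[(tert-butyldimethylsilyl)oxy]ethyl}-8-[(4-methoxybenzyl)oxy]octa-2,6-dien-1-ol; 15 methyl 3-chloro-2-(4-methylpent-3-en-1-yl)prop-2-enoate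
Product: 16 methyl (2E)-3-{[(2Z,6Z)-2,7-bis{2-[(tert-butyldimethylsilyl)oxy]ethyl}-8-[(4-methoxybenzyl)oxy]octa-2,6-dien-1-yl]oxy}-2-(4-methylpent-3-en-1-yl)prop-2-enoate
Conditions: NaH, THF, 0 °C; then 15 (1.2 equiv), 0 °C to rt
Reagents that add atoms: none
Why: nucleophilic vinylic substitution (addition–elimination) of the allylic alkoxide on the β-chloroacrylate should give the conjugated (E)-β-alkoxyacrylate, the thermodynamic isomer, on a substrate with a single free hydroxyl group.

Step 13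
Reactants: 16 methyl (2E)-3-{[(2Z,6Z)-2,7-bis{2-[(tert-butyldimethylsilyl)oxy]ethyl}-8-[(4-methoxybenzyl)oxy]octa-2,6-dien-1-yl]oxy}-2-(4-methylpent-3-en-1-yl)prop-2-enoate
Product: 17 methyl (2E)-3-{[(2Z,6Z)-2,7-bis{2-[(tert-butyldimethylsilyl)oxy]ethyl}-8-hydroxyocta-2,6-dien-1-yl]oxy}-2-(4-methylpent-3-en-1-yl)prop-2-enoate
Conditions: DDQ (1.2 equiv), CH2Cl2/pH 7 phosphate buffer, 0 °C
Reagents that add atoms: none
Why: oxidative cleavage of the 4-methoxybenzyl ether by DDQ (hydride abstraction to the oxocarbenium ion, then hydrolysis) frees the second allylic alcohol without touching the silyl ethers, the vinylogous carbonate or the trisubstituted alkenes.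

Step 14
Reactants: 17 methyl (2E)-3-{[(2Z,6Z)-2,7-bis{2-[(tert-butyldimethylsilyl)oxy]ethyl}-8-hydroxyocta-2,6-dien-1-yl]oxy}-2-(4-methylpent-3-en-1-yl)prop-2-enoate; 15 methyl 3-chloro-2-(4-methylpent-3-en-1-yl)prop-2-enoate
Product: 18 dimethyl (2E,2'E)-3,3'-{[(2Z,6Z)-2,7-bis{2-[(tert-butyldimethylsilyl)oxy]ethyl}octa-2,6-diene-1,8-diyl]bis(oxy)}bis[2-(4-methylpent-3-en-1-yl)prop-2-enoate]
Conditions: NaH, THF, 0 °C; then 15 (1.2 equiv), 0 °C to rt
Reagents that add atoms: none
Why: the second nucleophilic vinylic substitution completes the C2-symmetric bis[(E)-β-alkoxyacrylate]; it is done before the iodides exist so that no alkoxide can close a tetrahydrofuran.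

Step 15
Reactants: 18 dimethyl (2E,2'E)-3,3'-{[(2Z,6Z)-2,7-bis{2-[(tert-butyldimethylsilyl)oxy]ethyl}octa-2,6-diene-1,8-diyl]bis(oxy)}bis[2-(4-methylpent-3-en-1-yl)prop-2-enoate]
Product: 19 (2E,2'E)-3,3'-{[(2Z,6Z)-2,7-bis{2-[(tert-butyldimethylsilyl)oxy]ethyl}octa-2,6-diene-1,8-diyl]bis(oxy)}bis[2-(4-methylpent-3-en-1-yl)prop-2-enoic acid]
Conditions: Me3SnOH, ClCH2CH2Cl, 70 °C; aq. HCl work-up
Reagents that add atoms: trimethyltin hydroxide, C[Sn](C)(C)O
Why: neutral tin-hydroxide ester hydrolysis cleaves the hindered vinylogous carbonate esters without hydroxide attack at the enol-ether carbon or loss of the silyl ethers.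

Step 16
Reactants: 19 (2E,2'E)-3,3'-{[(2Z,6Z)-2,7-bis{2-[(tert-butyldimethylsilyl)oxy]ethyl}octa-2,6-diene-1,8-diyl]bis(oxy)}bis[2-(4-methylpent-3-en-1-yl)prop-2-enoic acid]
Product: 20 diethyl N,N'-{(2E,2'E)-3,3'-{[(2Z,6Z)-2,7-bis{2-[(tert-butyldimethylsilyl)oxy]ethyl}octa-2,6-diene-1,8-diyl]bis(oxy)}bis[2-(4-methylpent-3-en-1-yl)prop-2-enoyl]}dicarbamate
Conditions: EtO2C–N=C=O (2.4 equiv), Et3N (cat.), toluene, 0 to 50 °C
Reagents that add atoms: ethoxycarbonyl isocyanate, CCOC(=O)N=C=O
Why: the acid adds to the activated isocyanate and the mixed carbamic anhydride loses CO2 with O-to-N acyl shift, giving the N–H acylcarbamate that serves as the two-point binding site in step 19.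

Step 17
Reactants: 20 diethyl N,N'-{(2E,2'E)-3,3'-{[(2Z,6Z)-2,7-bis{2-[(tert-butyldimethylsilyl)oxy]ethyl}octa-2,6-diene-1,8-diyl]bis(oxy)}bis[2-(4-methylpent-3-en-1-yl)prop-2-enoyl]}dicarbamate
Product: 21 diethyl N,N'-{(2E,2'E)-3,3'-{[(2Z,6Z)-2,7-bis(2-hydroxyethyl)octa-2,6-diene-1,8-diyl]bis(oxy)}bis[2-(4-methylpent-3-en-1-yl)prop-2-enoyl]}dicarbamate
Conditions: HF·pyridine, pyridine, THF, 0 °C to rt
Reagents that add atoms: none
Why: buffered fluoride cleaves the primary silyl ethers while the acylcarbamates and the vinylogous esters are stable.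

Step 18
Reactants: 21 diethyl N,N'-{(2E,2'E)-3,3'-{[(2Z,6Z)-2,7-bis(2-hydroxyethyl)octa-2,6-diene-1,8-diyl]bis(oxy)}bis[2-(4-methylpent-3-en-1-yl)prop-2-enoyl]}dicarbamate
Product: 22 diethyl N,N'-{(2E,2'E)-3,3'-{[(2Z,6Z)-2,7-bis(2-iodoethyl)octa-2,6-diene-1,8-diyl]bis(oxy)}bis[2-(4-methylpent-3-en-1-yl)prop-2-enoyl]}dicarbamate
Conditions: I2, PPh3, imidazole, CH2Cl2, 0 °C
Reagents that add atoms: iodine, II
Why: Appel-type iodination (SN2 on the alkoxyphosphonium ion) converts the homoallylic primary alcohols into the radical precursors under neutral conditions.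

Step 19
Reactants: 22 diethyl N,N'-{(2E,2'E)-3,3'-{[(2Z,6Z)-2,7-bis(2-iodoethyl)octa-2,6-diene-1,8-diyl]bis(oxy)}bis[2-(4-methylpent-3-en-1-yl)prop-2-enoyl]}dicarbamate
Product: 24 (2R,2'R)-2,2'-[(2R,2'R,5Z,5'Z)-5,5'-(butane-1,4-diylidene)bis(oxane-5,2-diyl)]bis[N-(ethoxycarbonyl)-6-methylhept-5-enamide], via monocyclized iodide 23 (not isolated)
Conditions: Mg(NTf2)2 (2.2 equiv), 2,2'-(cyclopropane-1,1-diyl)bis[cis-3a,8a-dihydro-8H-indeno[1,2-d]oxazole] (2.4 equiv, used as whichever enantiomer delivers 24), 4 Å MS, CH2Cl2 (high dilution), −78 °C; Bu3SnH (syringe pump), Et3B/air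
Reagents that add atoms: none
Why: Proposed new method: Et3B/O2 starts a tin chain in which Bu3Sn• abstracts iodine from each CH2I, the primary radical at oxane C-3 adds to C-2, the β-carbon of the (E)-β-alkoxyacrylimide held as a six-membered two-point chelate on the chiral magnesium bis(oxazoline) Lewis acid, and the resulting tertiary α-acyl radical takes hydrogen from Bu3SnH. The closest known reaction types are the radical cyclization of β-alkoxyacrylates to 2-substituted oxanes and the chiral-Lewis-acid-mediated enantioselective radical conjugate addition/hydrogen-atom transfer to α-substituted β-oxygenated acrylimides; their union in a ring closure is new. Each oxane closes in the 6-exo-trig mode through a chair-like transition state. C-2 should be set by the ligand, which shields one face of the chelated acrylimide; the adjacent side-chain centre should be set by substrate control, hydrogen arriving anti to the ring CH2 of the new oxane in the allylic-strain-minimized radical conformer (exocyclic effect), which gives the 2,1'-anti pair. The step needs enantioface selectivity at two remote sites (residual error should end largely in a separable meso isomer), ring closure faster than direct reduction or reversible 3-exo attack on the neighbouring Z-alkene, and inert prenyl groups. Lewis-acid activation of the acceptor, slow addition of Bu3SnH at high dilution and the 4-exo/5-endo relation of the prenyl alkene to the α-radical should secure these.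

Step 20
Reactants: 24 (2R,2'R)-2,2'-[(2R,2'R,5Z,5'Z)-5,5'-(butane-1,4-diylidene)bis(oxane-5,2-diyl)]bis[N-(ethoxycarbonyl)-6-methylhept-5-enamide]
Product: 25 (2S,2'S)-2,2'-[(2R,2'R,5Z,5'Z)-5,5'-(butane-1,4-diylidene)bis(oxane-5,2-diyl)]bis(6-methylhept-5-en-1-ol)
Conditions: LiBH4, MeOH (2 equiv), THF, 0 °C to rt
Reagents that add atoms: none
Why: hydride should attack the more electrophilic acyl carbonyl of the N-acylcarbamate (reductive cleavage as for N-acyl oxazolidinones), releasing ethyl carbamate without enolizing the α-centre.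

Step 21
Reactants: 25 (2S,2'S)-2,2'-[(2R,2'R,5Z,5'Z)-5,5'-(butane-1,4-diylidene)bis(oxane-5,2-diyl)]bis(6-methylhept-5-en-1-ol)
Product: 26 (2R,2'R)-2,2'-[(2R,2'R,5Z,5'Z)-5,5'-(butane-1,4-diylidene)bis(oxane-5,2-diyl)]bis(6-methylhept-5-enal)
Conditions: Dess–Martin periodinane, NaHCO3, CH2Cl2, 0 °C to rt; used crude
Reagents that add atoms: none
Why: buffered Dess–Martin oxidation gives the α-branched β-alkoxy aldehydes without epimerization or β-elimination.

Step 22
Reactants: 26 (2R,2'R)-2,2'-[(2R,2'R,5Z,5'Z)-5,5'-(butane-1,4-diylidene)bis(oxane-5,2-diyl)]bis(6-methylhept-5-enal)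
Product: 27 testudinariol A, (1S,1'S,2R,2'R,5S,5'S)-5,5'-[(2R,2'R,5Z,5'Z)-5,5'-(butane-1,4-diylidene)bis(oxane-5,2-diyl)]bis[2-(prop-1-en-2-yl)cyclopentan-1-ol]
Conditions: Me2AlCl (2.2 equiv), CH2Cl2, −78 °C
Reagents that add atoms: none
Why: type 1 intramolecular carbonyl-ene reaction in which the concerted six-membered hydrogen transfer from a prenyl methyl to the aluminium-bound oxygen forces OH and isopropenyl cis, while the oxanyl group on the α-carbon should sit pseudo-equatorial and anti to the O–Al group (OH trans to oxanyl), so the existing α-centre relays both new centres of each ring.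

**Compound list**

1 | methyl 2-[bis(2,2,2-trifluoroethoxy)phosphoryl]acetate | COC(=O)CP(=O)(OCC(F)(F)F)OCC(F)(F)F | starting material
2 | tert-butyl(2-iodoethoxy)dimethylsilane | CC(C)(C)[Si](C)(C)OCCI | starting material
3 | methyl 2-[bis(2,2,2-trifluoroethoxy)phosphoryl]-4-[(tert-butyldimethylsilyl)oxy]butanoate (racemic) | COC(=O)C(CCO[Si](C)(C)C(C)(C)C)P(=O)(OCC(F)(F)F)OCC(F)(F)F | intermediate
4 | methyl 4,4-dimethoxybutanoate | COC(=O)CCC(OC)OC | starting material
5 | 4,4-dimethoxybutanal | O=CCCC(OC)OC | intermediate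
6 | methyl (2Z)-2-{2-[(tert-butyldimethylsilyl)oxy]ethyl}-6,6-dimethoxyhex-2-enoate | COC(=O)/C(CCO[Si](C)(C)C(C)(C)C)=C\CCC(OC)OC | intermediate
7 | (2Z)-2-{2-[(tert-butyldimethylsilyl)oxy]ethyl}-6,6-dimethoxyhex-2-en-1-ol | OC/C(CCO[Si](C)(C)C(C)(C)C)=C\CCC(OC)OC | intermediate
8 | 1-({[(2Z)-2-{2-[(tert-butyldimethylsilyl)oxy]ethyl}-6,6-dimethoxyhex-2-en-1-yl]oxy}methyl)-4-methoxybenzene (4-methoxybenzyl ether of 7) | COc1ccc(COC/C(CCO[Si](C)(C)C(C)(C)C)=C\CCC(OC)OC)cc1 | intermediate
9 | (4Z)-5-{2-[(tert-butyldimethylsilyl)oxy]ethyl}-6-[(4-methoxybenzyl)oxy]hex-4-enal | COc1ccc(COC/C(CCO[Si](C)(C)C(C)(C)C)=C\CCC=O)cc1 | intermediate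
10 | methyl (2Z,6Z)-2,7-bis{2-[(tert-butyldimethylsilyl)oxy]ethyl}-8-[(4-methoxybenzyl)oxy]octa-2,6-dienoate | COC(=O)/C(CCO[Si](C)(C)C(C)(C)C)=C\CC/C=C(/CCO[Si](C)(C)C(C)(C)C)COCc1ccc(OC)cc1 | intermediate
11 | (2Z,6Z)-2,7-bis{2-[(tert-butyldimethylsilyl)oxy]ethyl}-8-[(4-methoxybenzyl)oxy]octa-2,6-dien-1-ol | OC/C(CCO[Si](C)(C)C(C)(C)C)=C\CC/C=C(/CCO[Si](C)(C)C(C)(C)C)COCc1ccc(OC)cc1 | intermediate
12 | methyl hex-5-enoate | COC(=O)CCCC=C | starting material
13 | methyl 6-methylhept-5-enoate | COC(=O)CCCC=C(C)C | intermediate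
14 | methyl 2-formyl-6-methylhept-5-enoate (racemic; mainly the hydroxymethylene enol) | COC(=O)C(C=O)CCC=C(C)C | intermediate
15 | methyl 3-chloro-2-(4-methylpent-3-en-1-yl)prop-2-enoate (E/Z mixture) | COC(=O)C(=CCl)CCC=C(C)C | intermediate
16 | methyl (2E)-3-{[(2Z,6Z)-2,7-bis{2-[(tert-butyldimethylsilyl)oxy]ethyl}-8-[(4-methoxybenzyl)oxy]octa-2,6-dien-1-yl]oxy}-2-(4-methylpent-3-en-1-yl)prop-2-enoate | COC(=O)/C(CCC=C(C)C)=C/OC/C(CCO[Si](C)(C)C(C)(C)C)=C\CC/C=C(/CCO[Si](C)(C)C(C)(C)C)COCc1ccc(OC)cc1 | intermediate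
17 | methyl (2E)-3-{[(2Z,6Z)-2,7-bis{2-[(tert-butyldimethylsilyl)oxy]ethyl}-8-hydroxyocta-2,6-dien-1-yl]oxy}-2-(4-methylpent-3-en-1-yl)prop-2-enoate | COC(=O)/C(CCC=C(C)C)=C/OC/C(CCO[Si](C)(C)C(C)(C)C)=C\CC/C=C(/CCO[Si](C)(C)C(C)(C)C)CO | intermediate
18 | dimethyl (2E,2'E)-3,3'-{[(2Z,6Z)-2,7-bis{2-[(tert-butyldimethylsilyl)oxy]ethyl}octa-2,6-diene-1,8-diyl]bis(oxy)}bis[2-(4-methylpent-3-en-1-yl)prop-2-enoate] | COC(=O)/C(CCC=C(C)C)=C/OC/C(CCO[Si](C)(C)C(C)(C)C)=C\CC/C=C(/CCO[Si](C)(C)C(C)(C)C)CO/C=C(\CCC=C(C)C)C(=O)OC | intermediate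
19 | (2E,2'E)-3,3'-{[(2Z,6Z)-2,7-bis{2-[(tert-butyldimethylsilyl)oxy]ethyl}octa-2,6-diene-1,8-diyl]bis(oxy)}bis[2-(4-methylpent-3-en-1-yl)prop-2-enoic acid] | OC(=O)/C(CCC=C(C)C)=C/OC/C(CCO[Si](C)(C)C(C)(C)C)=C\CC/C=C(/CCO[Si](C)(C)C(C)(C)C)CO/C=C(\CCC=C(C)C)C(O)=O | intermediate
20 | diethyl N,N'-{(2E,2'E)-3,3'-{[(2Z,6Z)-2,7-bis{2-[(tert-butyldimethylsilyl)oxy]ethyl}octa-2,6-diene-1,8-diyl]bis(oxy)}bis[2-(4-methylpent-3-en-1-yl)prop-2-enoyl]}dicarbamate (each CO2H of 19 as C(=O)NHCO2Et) | CCOC(=O)NC(=O)/C(CCC=C(C)C)=C/OC/C(CCO[Si](C)(C)C(C)(C)C)=C\CC/C=C(/CCO[Si](C)(C)C(C)(C)C)CO/C=C(\CCC=C(C)C)C(=O)NC(=O)OCC | intermediate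
21 | diethyl N,N'-{(2E,2'E)-3,3'-{[(2Z,6Z)-2,7-bis(2-hydroxyethyl)octa-2,6-diene-1,8-diyl]bis(oxy)}bis[2-(4-methylpent-3-en-1-yl)prop-2-enoyl]}dicarbamate | CCOC(=O)NC(=O)/C(CCC=C(C)C)=C/OC/C(CCO)=C\CC/C=C(/CCO)CO/C=C(\CCC=C(C)C)C(=O)NC(=O)OCC | intermediate
22 | diethyl N,N'-{(2E,2'E)-3,3'-{[(2Z,6Z)-2,7-bis(2-iodoethyl)octa-2,6-diene-1,8-diyl]bis(oxy)}bis[2-(4-methylpent-3-en-1-yl)prop-2-enoyl]}dicarbamate | CCOC(=O)NC(=O)/C(CCC=C(C)C)=C/OC/C(CCI)=C\CC/C=C(/CCI)CO/C=C(\CCC=C(C)C)C(=O)NC(=O)OCC | intermediate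
23 | monocyclized iodide: ethyl N-[(2R)-2-{(2R,5Z)-5-[(4Z)-6-{[(1E)-3-[(ethoxycarbonyl)amino]-2-(4-methylpent-3-en-1-yl)-3-oxoprop-1-en-1-yl]oxy}-5-(2-iodoethyl)hex-4-en-1-ylidene]oxan-2-yl}-6-methylhept-5-enoyl]carbamate | CCOC(=O)NC(=O)[C@H](CCC=C(C)C)[C@H]1CC/C(=C/CC/C=C(/CCI)CO/C=C(\CCC=C(C)C)C(=O)NC(=O)OCC)CO1 | intermediate
24 | (2R,2'R)-2,2'-[(2R,2'R,5Z,5'Z)-5,5'-(butane-1,4-diylidene)bis(oxane-5,2-diyl)]bis[N-(ethoxycarbonyl)-6-methylhept-5-enamide] | CCOC(=O)NC(=O)[C@H](CCC=C(C)C)[C@H]1CC/C(=C/CC/C=C2/CC[C@H]([C@@H](CCC=C(C)C)C(=O)NC(=O)OCC)OC2)CO1 | intermediate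
25 | (2S,2'S)-2,2'-[(2R,2'R,5Z,5'Z)-5,5'-(butane-1,4-diylidene)bis(oxane-5,2-diyl)]bis(6-methylhept-5-en-1-ol) | OC[C@H](CCC=C(C)C)[C@H]1CC/C(=C/CC/C=C2/CC[C@H]([C@@H](CCC=C(C)C)CO)OC2)CO1 | intermediate
26 | (2R,2'R)-2,2'-[(2R,2'R,5Z,5'Z)-5,5'-(butane-1,4-diylidene)bis(oxane-5,2-diyl)]bis(6-methylhept-5-enal) | O=C[C@H](CCC=C(C)C)[C@H]1CC/C(=C/CC/C=C2/CC[C@H]([C@@H](CCC=C(C)C)C=O)OC2)CO1 | intermediate
27 | testudinariol A, (1S,1'S,2R,2'R,5S,5'S)-5,5'-[(2R,2'R,5Z,5'Z)-5,5'-(butane-1,4-diylidene)bis(oxane-5,2-diyl)]bis[2-(prop-1-en-2-yl)cyclopentan-1-ol] | C=C(C)[C@H]1CC[C@H]([C@H]2CC/C(=C/CC/C=C3/CC[C@H]([C@H]4CC[C@H](C(=C)C)[C@@H]4O)OC3)CO2)[C@H]1O | target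

**Step count**

Total step count: 22. Longest linear sequence: 18 steps (1 → 3 → 6 → 7 → 8 → 9 → 10 → 11 → 16 → 17 → 18 → 19 → 20 → 21 → 22 → 24 → 25 → 26 → 27; the branch from 4 is equally long, the branch from 12 has 14 steps).

**Steps most likely to fail**

1. Step 19 (Proposed new method). The Lewis acid may be held by the ether oxygens, or a background cyclization on unligated substrate may erode enantioface selection at one or both termini. The primary radical may be reduced before it closes. Reversible 3-exo attack on the neighbouring trisubstituted alkene may scramble the Z geometry. The magnesium-bound allyl vinyl ether may undergo a Claisen-type shift. Fallback (known chemistry, substrate control plus resolution), setting out from 18: HF·pyridine should give the dimethyl ester diol F1, and Appel iodination the dimethyl ester diiodide F2. Bu3SnH and AIBN in benzene at 80 °C under syringe-pump addition should close both oxanes by the β-alkoxyacrylate radical cyclization with anti hydrogen transfer. This should give the bis(oxane) dimethyl ester F3 as a statistical mixture of the racemic C2-symmetric isomer and the meso isomer. Reduction with iBu2AlH, chromatographic removal of the meso diol and resolution of the racemic diol on a chiral stationary phase should return the route at 25. The cost is a theoretical ceiling of one quarter of the material.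

2. Step 16. The deactivated vinylogous carbonic acid may add too slowly to the isocyanate, the mixed carbamic anhydride may collapse to the symmetric acid anhydride instead of losing CO2, or the warmed allyl vinyl ether may rearrange. Fallback (reversed polarity of the N-acylation), setting out from 19: 1-chloro-N,N,2-trimethylprop-1-en-1-amine in CH2Cl2 at 0 °C should give, under neutral conditions, the bis(acid chloride) F4. Acylation of the sodium salt of ethyl carbamate (NaH, THF, 0 °C, two equivalents per acyl chloride) returns the route at 20.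

3. Step 12. The vinylic substitution may stall, the alkoxide may attack the ester carbonyl instead of the β-carbon, or the enol ether may form as an E/Z mixture. Fallback (reversed polarity of the ether formation), setting out from 11: CBr4/PPh3 should give the allylic bromide F5. O-alkylation of the potassium enolate of 14 (K2CO3, DMF, rt) with it should then give the enol ether, returning the route at 16. C-alkylation would create a quaternary centre and is disfavoured.

Further compounds
F1 | step 19 | dimethyl (2E,2'E)-3,3'-{[(2Z,6Z)-2,7-bis(2-hydroxyethyl)octa-2,6-diene-1,8-diyl]bis(oxy)}bis[2-(4-methylpent-3-en-1-yl)prop-2-enoate] | COC(=O)/C(CCC=C(C)C)=C/OC/C(CCO)=C\CC/C=C(/CCO)CO/C=C(\CCC=C(C)C)C(=O)OC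
F2 | step 19 | dimethyl (2E,2'E)-3,3'-{[(2Z,6Z)-2,7-bis(2-iodoethyl)octa-2,6-diene-1,8-diyl]bis(oxy)}bis[2-(4-methylpent-3-en-1-yl)prop-2-enoate] | COC(=O)/C(CCC=C(C)C)=C/OC/C(CCI)=C\CC/C=C(/CCI)CO/C=C(\CCC=C(C)C)C(=O)OC
F3 | step 19 | dimethyl (2R,2'R)-2,2'-[(2R,2'R,5Z,5'Z)-5,5'-(butane-1,4-diylidene)bis(oxane-5,2-diyl)]bis(6-methylhept-5-enoate) (wanted isomer shown; formed together with its enantiomer and the meso isomer) | COC(=O)[C@H](CCC=C(C)C)[C@H]1CC/C(=C/CC/C=C2/CC[C@H]([C@@H](CCC=C(C)C)C(=O)OC)OC2)CO1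
F4 | step 16 | (2E,2'E)-3,3'-{[(2Z,6Z)-2,7-bis{2-[(tert-butyldimethylsilyl)oxy]ethyl}octa-2,6-diene-1,8-diyl]bis(oxy)}bis[2-(4-methylpent-3-en-1-yl)prop-2-enoyl chloride] | ClC(=O)/C(CCC=C(C)C)=C/OC/C(CCO[Si](C)(C)C(C)(C)C)=C\CC/C=C(/CCO[Si](C)(C)C(C)(C)C)CO/C=C(\CCC=C(C)C)C(Cl)=O
F5 | step 12 | (2Z,6Z)-1-bromo-2,7-bis{2-[(tert-butyldimethylsilyl)oxy]ethyl}-8-[(4-methoxybenzyl)oxy]octa-2,6-diene | BrC/C(CCO[Si](C)(C)C(C)(C)C)=C\CC/C=C(/CCO[Si](C)(C)C(C)(C)C)COCc1ccc(OC)cc1
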